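Neither earlier run can be copied onto the flask, because neither ever held its charge of starting material, and a rate read at one charge does not hold at another.

| flask | starting material | reagent | free catalyst | remark | time |
|---|---|---|---|---|---|
| south-west | 0.022 M | 0.22 M | 4.4 mM | run made earlier |  |
| north-east | 0.088 M | 0.22 M | 4.4 mM | run made earlier |  |
| flask | 0.044 M | 0.220 M | 4.4 mM |  | 30 h |

| run | time / h | starting material / % | target / % | catalyst intermediate B / % |
|---|---|---|---|---|
| south-west | 4.00 | 76.6 | 20.9 | 2.7 |
| south-west | 8.00 | 56.8 | 40.5 | 2.5 |
| south-west | 10.0 | 49.2 | 48.2 | 2.8 |
| south-west | 15.0 | 33.4 | 63.7 | 2.8 |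
| south-west | 20.0 | 21.7 | 74.2 | 3.2 |
| north-east | 1.50 | 95.9 | 3.6 | 0.6 |
| north-east | 5.00 | 87.8 | 11.0 | 1.0 |
| north-east | 8.00 | 81.7 | 16.4 | 2.0 |
| north-east | 12.0 | 76.0 | 22.9 | 1.9 |
| north-east | 20.0 | 67.1 | 30.4 | 2.3 |

(standard deviation of a reading: 0.3 percentage points)

* the species in which most of what was charged as starting material, at 30 h sits (catalyst intermediate B / starting material / target)
* the largest share itself, whichever of these holds it, in percent of the starting material charged



Take the charged c(starting material), multiply by the natural log of charged over remaining, and divide by the time. At the last readings this gives 1.68 mM h⁻¹ in south-west and 1.76 mM h⁻¹ in north-east, nearly equal although the charges differ by a factor of 4.00. But this figure is no constant of either run, for at 8.00 h the same reckoning gives 1.56 mM h⁻¹ in south-west and 2.22 mM h⁻¹ in north-east, so the near-equality at the last readings is a crossing of one figure that rises and another that falls. Since the flask's charge lies between the two runs' charges, I freeze the mean of the last readings, 1.72 mM h⁻¹, as a rough working figure of my own and call it the drain. For the flask that leaves 31.0% of the starting material at 30 h, and setting aside the 3.2% last read in catalyst intermediate B in south-west, I expect target at 65.8%.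

The forecast holds a different view, of saturating catalyst “leaving about 75% of catalyst active”, and it also names target, but at 78%, between 71% and 84%, which is higher than my figure.

The flask gives target at 65.2%.

    reagent + free catalyst → catalyst intermediate A (k = 0.00120 L mol⁻¹ s⁻¹)
    starting material + catalyst intermediate A → catalyst intermediate B (k = 0.00920 L mol⁻¹ s⁻¹)
    catalyst intermediate B ⇌ free catalyst + target (K = 0.0310 M, k = 0.00160 s⁻¹)
    reagent ⇌ dormant form (K = 3.10, k = 1.30 × 10⁻⁵ s⁻¹)

The flask left 31.1% of its starting material against my 31.0%, but it did not keep a constant drain: reckoned from its own amounts, the drain reads 1.87 mM h⁻¹ at 15.0 h, 1.72 mM h⁻¹ at 30 h and 1.67 mM h⁻¹ at 2.0 d, so the match at 30 h is a sliding figure passing the frozen one, which at 2.0 d leaves 15.3% where the simulated value is 16.2%. The forecast's figure is close to what taking over the last reading of target in south-west gives, a view that belongs to that run's charge, where target stood at 74.2%. Part of the flask's shortfall is reagent passing into dormant form within the time allowed: with that path taken away, target in the flask stands at 81.1% instead of 65.2%.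

The readings were generated by integration with made-up constants; the scatter is artificial.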